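**Retrosynthetic overview**

1. The route rests on side-chain carbon C1', which is bonded at once to ring carbon C2 of the naphthazarin bicycle, to vinyl carbon C2' and to the ester oxygen, so an aryl, an enal and an acyl fragment can meet there.
2. Key disconnection: the C2–C1' bond and the ester O–acyl bond are made in one flask from the arylzinc of (1,4,5,8-tetramethoxynaphthalen-2-yl)boronic acid, (E)-4-methyl-4-(triethylsilyloxy)pent-2-enal and (R)-2-methylbutanoic anhydride under a chiral amino alcohol.
3. Fragments: the boronic acid from naphthazarin (reductive methylation, bromination, lithiation–borylation); the enal by cross-metathesis of 2-methylbut-3-en-2-ol with crotonaldehyde, then silylation; the anhydride from (R)-2-methylbutanoic acid.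
4. End game: desilylation, then unmasking of the naphthazarin with (NH4)2Ce(NO3)6 followed by AgO/HNO3 and Na2S2O4 reduction.
5. Ring order: no ring is formed; both six-membered carbocycles come from naphthazarin and are only masked and unmasked.

Key step: step 7

Remark (assumption): naphthazarins are rapidly interconverting tautomers, so the product of step 10 is the compound of the target SMILES whichever ring is drawn as the quinone.

**Route**

Step 1
Reactants: 1 naphthazarin (5,8-dihydroxy-1,4-naphthoquinone)
Product: 3 1,4,5,8-tetramethoxynaphthalene, via naphthalene-1,4,5,8-tetrol 2 (not isolated)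
Conditions: Na2S2O4, Bu4NBr (cat.), THF/H2O, rt, N2; then NaOH (aq), Me2SO4, rt
Reagents that add atoms: dimethyl sulfate, COS(=O)(=O)OC
Why: Dithionite reduces the quinone to the air-sensitive tetrol, whose four phenoxides are O-methylated by dimethyl sulfate under phase-transfer conditions (reductive methylation, Williamson ether synthesis).

Step 2
Reactants: 3 1,4,5,8-tetramethoxynaphthalene
Product: 4 2-bromo-1,4,5,8-tetramethoxynaphthalene
Conditions: NBS (1.0 equiv), CH2Cl2, rt, dark
Reagents that add atoms: N-bromosuccinimide, O=C1CCC(=O)N1Br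
Why: Electrophilic aromatic bromination of the electron-rich arene with one equivalent of NBS should stop at the monobromide, and because the four ring CH positions are equivalent only the 2-bromide can form.

Step 3
Reactants: 4 2-bromo-1,4,5,8-tetramethoxynaphthalene
Product: 7 (1,4,5,8-tetramethoxynaphthalen-2-yl)boronic acid, via aryllithium 5 (not isolated), via lithium triisopropoxyarylborate 6 (not isolated)
Conditions: n-BuLi, THF, −78 °C; B(OiPr)3, −78 °C → rt; 1 M HCl to pH 5, 0 °C
Reagents that add atoms: triisopropyl borate, CC(C)OB(OC(C)C)OC(C)C; water, O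
Why: Bromine–lithium exchange at −78 °C outruns any attack on the methyl ethers, and the aryllithium is trapped by the borate ester as an ate complex that hydrolyses to the boronic acid on mild acidification (lithiation–borylation).

Step 4
Reactants: 8 2-methylbut-3-en-2-ol; 9 (E)-crotonaldehyde
Product: 10 (E)-4-hydroxy-4-methylpent-2-enal
Conditions: second-generation Hoveyda–Grubbs catalyst RuCl2(H2IMes)(=CH-C6H4-2-OiPr) (2.5 mol%), 9 (3 equiv), CH2Cl2, 40 °C
Reagents that add atoms: none
Why: Olefin cross-metathesis between the slowly homodimerising tertiary allylic alcohol and the electron-poor crotonaldehyde, used in excess, should give the E-enal under thermodynamic control with loss of propene.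

Step 5
Reactants: 10 (E)-4-hydroxy-4-methylpent-2-enal
Product: 11 (E)-4-methyl-4-(triethylsilyloxy)pent-2-enal
Conditions: TESOTf, 2,6-lutidine, CH2Cl2, −78 °C
Reagents that add atoms: triethylsilyl trifluoromethanesulfonate, CC[Si](CC)(CC)OS(=O)(=O)C(F)(F)F
Why: Silyl triflate with a hindered base silylates the tertiary alcohol at low temperature, and since C4 is quaternary the enal has no γ-hydrogen from which a silyl dienol ether could form.

Step 6
Reactants: 12 (R)-2-methylbutanoic acid (two molecules per molecule of product)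
Product: 14 (R)-2-methylbutanoic anhydride, via O-acylisourea 13 (not isolated)
Conditions: 12 (2.0 equiv), DCC (1.0 equiv), CH2Cl2, 0 °C → rt; filter
Reagents that add atoms: (R)-2-methylbutanoic acid (the second molecule of 12, which is acylated by 13), CC[C@@H](C)C(=O)O
Why: Carbodiimide dehydration activates one molecule of acid as the O-acylisourea, which acylates a second molecule of the acid to give the symmetric anhydride and the urea, and as no base is present the α-stereocentre is not enolised.

Step 7
Reactants: 7 (1,4,5,8-tetramethoxynaphthalen-2-yl)boronic acid; 11 (E)-4-methyl-4-(triethylsilyloxy)pent-2-enal; 14 (R)-2-methylbutanoic anhydride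
Product: 17 (1R,2E)-4-methyl-1-(1,4,5,8-tetramethoxynaphthalen-2-yl)-4-(triethylsilyloxy)pent-2-en-1-yl (2R)-2-methylbutanoate, via aryl ethyl zinc 15 (not isolated), via ethylzinc alkoxide 16 (not isolated)
Conditions: 7 (2 equiv), Zn(C2H5)2 (6 equiv), toluene, 60 °C; then (−)-MIB [(2S)-3-exo-morpholinoisoborneol] (10 mol%), 11 (1 equiv), 0 °C; then 14 (4 equiv), 0 °C → rt; aq NH4Cl
Reagents that add atoms: none
Why: Boron-to-zinc exchange between 7 and Zn(C2H5)2 gives the mixed aryl ethyl zinc 15, and in the dinuclear zinc amino alkoxide formed from (−)-MIB one zinc binds and activates the carbonyl oxygen of 11 while the other delivers the aryl carbon, which migrates faster than ethyl, to the carbonyl carbon, forming C2–C1'. The closest known reaction type is the amino-alcohol-catalysed asymmetric aryl transfer from an arylboronic acid and Zn(C2H5)2 to aldehydes, enals included, followed by acylation of the zinc alkoxide with an anhydride before work-up, which here forms the ester C–O bond from 16 and 14. No ring is closed. C1' is set by the ligand: (−)-MIB, the enantiomer that delivers ethyl to the Si face of benzaldehyde (S alcohol), should deliver the aryl group to the Si face of the enal carbonyl, which is R here because aryl outranks vinyl, while the acyl stereocentre enters unchanged from 14. The step needs face selectivity, 1,2- over 1,4-addition and aryl over ethyl transfer; carbonyl-bound delivery from a hard organozinc, the quaternary silyloxy carbon C4' next to the β-position and the higher migratory aptitude of the aryl group should secure them, and the silyl ether leaves no acidic site for the zinc reagents. Acylation in the flask means that the benzylic allylic alcohol next to the electron-rich ring, which ionises easily, is never isolated.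

Step 8
Reactants: 17 (1R,2E)-4-methyl-1-(1,4,5,8-tetramethoxynaphthalen-2-yl)-4-(triethylsilyloxy)pent-2-en-1-yl (2R)-2-methylbutanoate
Product: 18 (1R,2E)-4-hydroxy-4-methyl-1-(1,4,5,8-tetramethoxynaphthalen-2-yl)pent-2-en-1-yl (2R)-2-methylbutanoate
Conditions: HF·pyridine, pyridine, THF, 0 °C → rt
Reagents that add atoms: none
Why: Fluoride-driven desilylation buffered with excess pyridine should remove the triethylsilyl ether without acid strong enough to ionise the benzylic allylic ester or base strong enough to cleave it.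

Step 9
Reactants: 18 (1R,2E)-4-hydroxy-4-methyl-1-(1,4,5,8-tetramethoxynaphthalen-2-yl)pent-2-en-1-yl (2R)-2-methylbutanoate
Product: 19 (1R,2E)-1-(1,4-dimethoxy-5,8-dioxo-5,8-dihydronaphthalen-2-yl)-4-hydroxy-4-methylpent-2-en-1-yl (2R)-2-methylbutanoate
Conditions: (NH4)2Ce(NO3)6 (2.5 equiv), MeCN/H2O, 0 °C; SiO2 chromatography
Reagents that add atoms: water, O
Why: Oxidative demethylation of a 1,4-dimethoxyarene by tetravalent cerium (two one-electron oxidations, attack of water, loss of methanol) gives a quinone and should stop after one ring because the fused quinone deactivates the other; the ring remote from the acyloxy-bearing side chain is expected to react preferentially, and any regioisomeric quinone that forms is removed on chromatography.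

Step 10
Reactants: 19 (1R,2E)-1-(1,4-dimethoxy-5,8-dioxo-5,8-dihydronaphthalen-2-yl)-4-hydroxy-4-methylpent-2-en-1-yl (2R)-2-methylbutanoate
Product: 21 (1R,2E)-1-(5,8-dihydroxy-1,4-dioxo-1,4-dihydronaphthalen-2-yl)-4-hydroxy-4-methylpent-2-en-1-yl (2R)-2-methylbutanoate, via naphthalene-1,4,5,8-tetrone 20 (not isolated)
Conditions: AgO, 6 M HNO3, acetone, rt, 5 min; then aq Na2S2O4 (1 equiv), CHCl3, 0 °C
Reagents that add atoms: water, O
Why: AgO in nitric acid is strong enough to demethylate the deactivated dimethoxy ring of 19 oxidatively to diquinone 20, and one equivalent of dithionite reduces this strongly oxidising tetrone by two electrons to the naphthazarin without touching C1'.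

**Compound list**

1 | naphthazarin (5,8-dihydroxy-1,4-naphthoquinone) | O=C1C=CC(=O)c2c(O)ccc(O)c12 | starting material
2 | naphthalene-1,4,5,8-tetrol (leuconaphthazarin, tetraphenol tautomer) | Oc1ccc(O)c2c(O)ccc(O)c12 | intermediate
3 | 1,4,5,8-tetramethoxynaphthalene | COc1ccc(OC)c2c(OC)ccc(OC)c12 | intermediate
4 | 2-bromo-1,4,5,8-tetramethoxynaphthalene | COc1cc(Br)c(OC)c2c(OC)ccc(OC)c12 | intermediate
5 | (1,4,5,8-tetramethoxynaphthalen-2-yl)lithium | [Li]c1cc(OC)c2c(OC)ccc(OC)c2c1OC | intermediate
6 | lithium triisopropoxy(1,4,5,8-tetramethoxynaphthalen-2-yl)borate | [Li+].CC(C)O[B-](OC(C)C)(OC(C)C)c1cc(OC)c2c(OC)ccc(OC)c2c1OC | intermediate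
7 | (1,4,5,8-tetramethoxynaphthalen-2-yl)boronic acid | COc1cc(B(O)O)c(OC)c2c(OC)ccc(OC)c12 | intermediate
8 | 2-methylbut-3-en-2-ol | C=CC(C)(C)O | starting material
9 | (E)-crotonaldehyde | C/C=C/C=O | starting material
10 | (E)-4-hydroxy-4-methylpent-2-enal | CC(C)(O)/C=C/C=O | intermediate
11 | (E)-4-methyl-4-(triethylsilyloxy)pent-2-enal | CC[Si](CC)(CC)OC(C)(C)/C=C/C=O | intermediate
12 | (R)-2-methylbutanoic acid | CC[C@@H](C)C(=O)O | starting material
13 | N,N'-dicyclohexyl-O-[(2R)-2-methylbutanoyl]isourea | CC[C@@H](C)C(=O)OC(=NC1CCCCC1)NC1CCCCC1 | intermediate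
14 | (R)-2-methylbutanoic anhydride | CC[C@@H](C)C(=O)OC(=O)[C@H](C)CC | intermediate
15 | ethyl(1,4,5,8-tetramethoxynaphthalen-2-yl)zinc | CC[Zn]c1cc(OC)c2c(OC)ccc(OC)c2c1OC | intermediate
16 | ethylzinc (1R,2E)-4-methyl-1-(1,4,5,8-tetramethoxynaphthalen-2-yl)-4-(triethylsilyloxy)pent-2-en-1-olate | CC[Zn]O[C@H](/C=C/C(C)(C)O[Si](CC)(CC)CC)c1cc(OC)c2c(OC)ccc(OC)c2c1OC | intermediate
17 | (1R,2E)-4-methyl-1-(1,4,5,8-tetramethoxynaphthalen-2-yl)-4-(triethylsilyloxy)pent-2-en-1-yl (2R)-2-methylbutanoate | CC[C@@H](C)C(=O)O[C@H](/C=C/C(C)(C)O[Si](CC)(CC)CC)c1cc(OC)c2c(OC)ccc(OC)c2c1OC | intermediate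
18 | (1R,2E)-4-hydroxy-4-methyl-1-(1,4,5,8-tetramethoxynaphthalen-2-yl)pent-2-en-1-yl (2R)-2-methylbutanoate | CC[C@@H](C)C(=O)O[C@H](/C=C/C(C)(C)O)c1cc(OC)c2c(OC)ccc(OC)c2c1OC | intermediate
19 | (1R,2E)-1-(1,4-dimethoxy-5,8-dioxo-5,8-dihydronaphthalen-2-yl)-4-hydroxy-4-methylpent-2-en-1-yl (2R)-2-methylbutanoate | CC[C@@H](C)C(=O)O[C@H](/C=C/C(C)(C)O)c1cc(OC)c2C(=O)C=CC(=O)c2c1OC | intermediate
20 | (1R,2E)-4-hydroxy-4-methyl-1-(1,4,5,8-tetraoxo-1,4,5,8-tetrahydronaphthalen-2-yl)pent-2-en-1-yl (2R)-2-methylbutanoate | CC[C@@H](C)C(=O)O[C@H](/C=C/C(C)(C)O)C1=CC(=O)C2=C(C1=O)C(=O)C=CC2=O | intermediate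
21 | (1R,2E)-1-(5,8-dihydroxy-1,4-dioxo-1,4-dihydronaphthalen-2-yl)-4-hydroxy-4-methylpent-2-en-1-yl (2R)-2-methylbutanoate | CC[C@@H](C)C(=O)O[C@H](/C=C/C(C)(C)O)C1=CC(=O)c2c(O)ccc(O)c2C1=O | target

**Step count**

Total: 10 steps. Longest linear sequence: 7 steps (1, 2, 3, 7, 8, 9, 10).

**Steps most likely to fail**

Step 7. Boron-to-zinc exchange and transfer of the ortho-methoxy, peri-crowded naphthyl group may be slow. Ethyl transfer and the ligand-free racemic addition could then compete and erode face selectivity, and acylation of the hindered zinc alkoxide by the α-branched anhydride may stall.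

The fallback reverses the polarity at C1' and uses the known asymmetric alkenylzinc addition to an aryl aldehyde. It sets out from 3, which Vilsmeier–Haack formylation (POCl3, DMF) should convert into 1,4,5,8-tetramethoxynaphthalene-2-carbaldehyde F1. Commercial 2-methylbut-3-yn-2-ol is silylated (TESCl, imidazole, DMF) to triethyl[(2-methylbut-3-yn-2-yl)oxy]silane F2. Hydroboration with dicyclohexylborane gives dicyclohexyl[(E)-3-methyl-3-(triethylsilyloxy)but-1-en-1-yl]borane F3. Exchange with Zn(C2H5)2 at −78 °C gives ethyl[(E)-3-methyl-3-(triethylsilyloxy)but-1-en-1-yl]zinc F4. F4 adds to F1 under (+)-MIB (10 mol%); the opposite ligand enantiomer is required because the incoming vinyl carbon now ranks below the aryl group, so Re-face delivery gives R. This forms the same ethylzinc alkoxide 16, which is acylated with 14 as in step 7, and the route is rejoined at 17.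

Step 10. The free tertiary allylic hydroxyl may ionise in nitric acid, leading to allylic transposition or dehydration to the diene. Over-reduction by dithionite to the leuco stage could also be followed by expulsion of the C1' carboxylate.

The fallback keeps the tertiary hydroxyl masked through both oxidations as a silyl ether that resists aqueous acid and removes it last. It sets out from 10, which TBSOTf and 2,6-lutidine convert into (E)-4-(tert-butyldimethylsilyloxy)-4-methylpent-2-enal F5. Coupling with 7 and 14 under the conditions of step 7 proceeds through ethylzinc (1R,2E)-4-(tert-butyldimethylsilyloxy)-4-methyl-1-(1,4,5,8-tetramethoxynaphthalen-2-yl)pent-2-en-1-olate F6. It gives (1R,2E)-4-(tert-butyldimethylsilyloxy)-4-methyl-1-(1,4,5,8-tetramethoxynaphthalen-2-yl)pent-2-en-1-yl (2R)-2-methylbutanoate F7. (NH4)2Ce(NO3)6 then oxidises the ring remote from the side chain, as in step 9, to give (1R,2E)-4-(tert-butyldimethylsilyloxy)-1-(1,4-dimethoxy-5,8-dioxo-5,8-dihydronaphthalen-2-yl)-4-methylpent-2-en-1-yl (2R)-2-methylbutanoate F8, purified on silica. AgO/HNO3 converts it into (1R,2E)-4-(tert-butyldimethylsilyloxy)-4-methyl-1-(1,4,5,8-tetraoxo-1,4,5,8-tetrahydronaphthalen-2-yl)pent-2-en-1-yl (2R)-2-methylbutanoate F9. One equivalent of Na2S2O4, added slowly at 0 °C, reduces it to (1R,2E)-4-(tert-butyldimethylsilyloxy)-1-(5,8-dihydroxy-1,4-dioxo-1,4-dihydronaphthalen-2-yl)-4-methylpent-2-en-1-yl (2R)-2-methylbutanoate F10. Prolonged treatment with HF·pyridine in THF at rt then removes the silyl group and the route is rejoined at 21.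

Step 4. Either alkene may homodimerise, the enal may deactivate the ruthenium carbene, and the volatile, water-soluble hydroxy enal may be lost on isolation.

The fallback replaces metathesis by carbonyl olefination. It sets out from 8, which TESOTf and 2,6-lutidine convert into triethyl[(2-methylbut-3-en-2-yl)oxy]silane F11. Ozonolysis (O3, CH2Cl2, −78 °C) proceeds through 3-[2-(triethylsilyloxy)propan-2-yl]-1,2,4-trioxolane F12, and reduction with PPh3 gives 2-methyl-2-(triethylsilyloxy)propanal F13. Wittig olefination with (triphenylphosphoranylidene)acetaldehyde (toluene, 80 °C) should give the E-enal directly, and the route is rejoined at 11.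

**Further compounds**

F1 | step 7 | 1,4,5,8-tetramethoxynaphthalene-2-carbaldehyde | COc1cc(C=O)c(OC)c2c(OC)ccc(OC)c12
F2 | step 7 | triethyl[(2-methylbut-3-yn-2-yl)oxy]silane | CC[Si](CC)(CC)OC(C)(C)C#C
F3 | step 7 | dicyclohexyl[(E)-3-methyl-3-(triethylsilyloxy)but-1-en-1-yl]borane | CC[Si](CC)(CC)OC(C)(C)/C=C/B(C1CCCCC1)C1CCCCC1
F4 | step 7 | ethyl[(E)-3-methyl-3-(triethylsilyloxy)but-1-en-1-yl]zinc | CC[Zn]/C=C/C(C)(C)O[Si](CC)(CC)CC
F5 | step 10 | (E)-4-(tert-butyldimethylsilyloxy)-4-methylpent-2-enal | CC(C)(C)[Si](C)(C)OC(C)(C)/C=C/C=O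
F6 | step 10 | ethylzinc (1R,2E)-4-(tert-butyldimethylsilyloxy)-4-methyl-1-(1,4,5,8-tetramethoxynaphthalen-2-yl)pent-2-en-1-olate | CC[Zn]O[C@H](/C=C/C(C)(C)O[Si](C)(C)C(C)(C)C)c1cc(OC)c2c(OC)ccc(OC)c2c1OC
F7 | step 10 | (1R,2E)-4-(tert-butyldimethylsilyloxy)-4-methyl-1-(1,4,5,8-tetramethoxynaphthalen-2-yl)pent-2-en-1-yl (2R)-2-methylbutanoate | CC[C@@H](C)C(=O)O[C@H](/C=C/C(C)(C)O[Si](C)(C)C(C)(C)C)c1cc(OC)c2c(OC)ccc(OC)c2c1OC
F8 | step 10 | (1R,2E)-4-(tert-butyldimethylsilyloxy)-1-(1,4-dimethoxy-5,8-dioxo-5,8-dihydronaphthalen-2-yl)-4-methylpent-2-en-1-yl (2R)-2-methylbutanoate | CC[C@@H](C)C(=O)O[C@H](/C=C/C(C)(C)O[Si](C)(C)C(C)(C)C)c1cc(OC)c2C(=O)C=CC(=O)c2c1OC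
F9 | step 10 | (1R,2E)-4-(tert-butyldimethylsilyloxy)-4-methyl-1-(1,4,5,8-tetraoxo-1,4,5,8-tetrahydronaphthalen-2-yl)pent-2-en-1-yl (2R)-2-methylbutanoate | CC[C@@H](C)C(=O)O[C@H](/C=C/C(C)(C)O[Si](C)(C)C(C)(C)C)C1=CC(=O)C2=C(C1=O)C(=O)C=CC2=O
F10 | step 10 | (1R,2E)-4-(tert-butyldimethylsilyloxy)-1-(5,8-dihydroxy-1,4-dioxo-1,4-dihydronaphthalen-2-yl)-4-methylpent-2-en-1-yl (2R)-2-methylbutanoate | CC[C@@H](C)C(=O)O[C@H](/C=C/C(C)(C)O[Si](C)(C)C(C)(C)C)C1=CC(=O)c2c(O)ccc(O)c2C1=O
F11 | step 4 | triethyl[(2-methylbut-3-en-2-yl)oxy]silane | CC[Si](CC)(CC)OC(C)(C)C=C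
F12 | step 4 | 3-[2-(triethylsilyloxy)propan-2-yl]-1,2,4-trioxolane | CC[Si](CC)(CC)OC(C)(C)C1OCOO1
F13 | step 4 | 2-methyl-2-(triethylsilyloxy)propanal | CC[Si](CC)(CC)OC(C)(C)C=O
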